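**Plan**

- Retrosynthesis: the 2-formyl group is traced back to a methyl ester (change of oxidation level only). The pyrrole is then cut at N1–C5 and C2–C3. The acyclic C3 partner is cut last at C3–C4, the acyl–alkynyl bond.
- Enabling feature: N1, C2 and the formyl carbon are the N, Cα and carboxyl carbon of glycine. C3 (carrying the C21 chain), C4 and C5 are the carbonyl carbon and the two alkyne carbons of tetracos-1-yn-3-one, which already has the oxidation level of the pyrrole.
- Forward order: docosanoic acid is converted to its Weinreb amide and ethynylated, so the chain is complete before any ring exists. The only ring forms in step 3 (N1–C5 first, then C2–C3). Ester to carbinol to aldehyde finishes the route.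
- Stereochemistry: the target has no stereocentre and no stereogenic double bond, so it is achiral and nothing has to be set. The only geometric element on the way is the Z-enaminone, fixed by its N–H···O=C hydrogen bond.

Key step: step 3

**Route**

Step 1
Reactants: 1 docosanoic acid; 2 N,O-dimethylhydroxylamine hydrochloride
Product: 4 N-methoxy-N-methyldocosanamide, via 1-docosanoylimidazole 3 (not isolated)
Conditions: CDI, THF, 40 °C; then 2, rt
Reagents that add atoms: N,O-dimethylhydroxylamine hydrochloride (2), CNOC.Cl
Why: CDI-mediated amidation through the acylimidazole is a standard Weinreb amide synthesis, the imidazole released from CDI frees the amine from its hydrochloride, and the saturated chain offers no competing site.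

Step 2
Reactants: 4 N-methoxy-N-methyldocosanamide; 5 ethynylmagnesium bromide
Product: 7 tetracos-1-yn-3-one, via bromomagnesium hemiaminal chelate 6 (not isolated)
Conditions: HC≡CMgBr (0.5 M in THF, excess), THF, 0 °C → rt; inverse quench into cold 1 M HCl
Reagents that add atoms: ethynylmagnesium bromide (5), C#C[Mg]Br
Why: Weinreb ketone synthesis, in which the magnesium chelate 6 survives until the quench so that only one ethynyl group adds, and pouring into cold acid protonates the released N,O-dimethylhydroxylamine before it can add to the new ynone.

Step 3
Reactants: 7 tetracos-1-yn-3-one; 8 glycine methyl ester hydrochloride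
Product: 11 methyl 3-henicosyl-1H-pyrrole-2-carboxylate, via Z-enaminone 9 (not isolated), via 3-hydroxy-2-pyrroline aldol 10 (not isolated)
Conditions: 8, Et3N, MeOH/THF, 0 °C → rt; then NaOMe, 3 Å MS, MeOH/THF, reflux
Reagents that add atoms: glycine methyl ester hydrochloride (8), Cl.NCC(=O)OC
Why: The amine freed by Et3N adds to the unsubstituted alkyne terminus of 7 (aza-Michael, N1–C5) to give the hydrogen-bonded Z-enaminone 9; methoxide then forms the glycinate ester enolate, which attacks the former ketone carbon (C2–C3) in an intramolecular aldol (Knoevenagel-type) addition, and E1cB loss of water from 10 aromatises the ring. The closest known reaction type is the alkoxide-mediated cyclisation of N-(3-oxoalk-1-enyl)glycinates, obtained from ynones or 1,3-dicarbonyl equivalents and glycine esters, to pyrrole-2-carboxylates. The single ring closes in a 5-(enolexo)-exo-trig mode, which the Z geometry of 9 allows because nitrogen and carbonyl lie on the same side of C4=C5. No stereocentre is created that survives, since both sp3 centres of 10 are lost on dehydration. The step needs 1,4- and not 1,2-addition of the amine, which the unhindered, strongly polarised terminal alkyne carbon should secure at 0 °C, so that the chain-bearing carbonyl carbon becomes C3 next to the ester. Methoxide is matched to the methyl ester and the sieves take up the water of condensation, so the ester should be neither scrambled nor saponified.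

Step 4
Reactants: 11 methyl 3-henicosyl-1H-pyrrole-2-carboxylate
Product: 12 (3-henicosyl-1H-pyrrol-2-yl)methanol
Conditions: LiAlH4 (excess), THF, 0 °C → rt; H2O/aq. NaOH work-up; crude product used at once
Reagents that add atoms: none
Why: Hydride reduction of an ester with LiAlH4, in which the N–H is deprotonated first and slows but does not stop reduction of the pyrrole-2-carboxylate, while the low temperature and basic work-up should keep the carbinol from ionising to an azafulvene.

Step 5
Reactants: 12 (3-henicosyl-1H-pyrrol-2-yl)methanol
Product: 13 3-henicosyl-1H-pyrrole-2-carbaldehyde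
Conditions: activated MnO2 (excess), CH2Cl2, rt
Reagents that add atoms: none
Why: MnO2 oxidation of an activated (benzylic-type, pyrrolyl) carbinol should stop at the aldehyde, which is stabilised as a vinylogous formamide, and leaves the N–H and the alkyl chain untouched.

**Compound list**

1 | docosanoic acid | CCCCCCCCCCCCCCCCCCCCCC(=O)O | starting material
2 | N,O-dimethylhydroxylamine hydrochloride | CNOC.Cl | starting material
3 | 1-docosanoylimidazole | CCCCCCCCCCCCCCCCCCCCCC(=O)n1ccnc1 | intermediate
4 | N-methoxy-N-methyldocosanamide | CCCCCCCCCCCCCCCCCCCCCC(=O)N(C)OC | intermediate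
5 | ethynylmagnesium bromide | C#C[Mg]Br | starting material
6 | bromomagnesium 3-[methoxy(methyl)amino]tetracos-1-yn-3-olate (racemic chelate) | CCCCCCCCCCCCCCCCCCCCCC(O[Mg]Br)(C#C)N(C)OC | intermediate
7 | tetracos-1-yn-3-one | CCCCCCCCCCCCCCCCCCCCCC(=O)C#C | intermediate
8 | glycine methyl ester hydrochloride | Cl.NCC(=O)OC | starting material
9 | methyl N-[(1Z)-3-oxotetracos-1-en-1-yl]glycinate | CCCCCCCCCCCCCCCCCCCCCC(=O)/C=C\NCC(=O)OC | intermediate
10 | methyl 3-henicosyl-3-hydroxy-2,3-dihydro-1H-pyrrole-2-carboxylate (racemic mixture of diastereomers) | CCCCCCCCCCCCCCCCCCCCCC1(O)C=CNC1C(=O)OC | intermediate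
11 | methyl 3-henicosyl-1H-pyrrole-2-carboxylate | CCCCCCCCCCCCCCCCCCCCCc1cc[nH]c1C(=O)OC | intermediate
12 | (3-henicosyl-1H-pyrrol-2-yl)methanol | CCCCCCCCCCCCCCCCCCCCCc1cc[nH]c1CO | intermediate
13 | 3-henicosyl-1H-pyrrole-2-carbaldehyde | CCCCCCCCCCCCCCCCCCCCCc1cc[nH]c1C=O | target

**Count**

Total steps: 5. Longest linear sequence: 5 steps, from docosanoic acid 1 to 13.

**Steps most likely to fail**

Step 3. Ring closure may stall after the conjugate addition. Methoxide can remove the N–H instead of the glycinate C–H, and the resulting vinylogous amide anion is a poor electrophile. On prolonged heating the ester may then be saponified, or the enaminone carbon C4 may attack the ester in a Dieckmann-type closure that leads to a 4-acyl-3-hydroxypyrrole. The fallback keeps the N1–C5 and C2–C3 bond formations but moves to the enone oxidation level with a sulfonamide nitrogen that carries no acidic hydrogen after addition. It sets out from Weinreb amide 4. Vinylmagnesium bromide in THF, with the same inverse acid quench, should give tetracos-1-en-3-one F1. Commercial methyl N-tosylglycinate and DBU in THF should add to the enone through nitrogen and then close by aldol addition of the sulfonamido ester carbon onto the ketone, giving methyl 3-henicosyl-3-hydroxy-1-tosylpyrrolidine-2-carboxylate F2. Dehydration with POCl3 in pyridine should give methyl 3-henicosyl-1-tosyl-2,5-dihydro-1H-pyrrole-2-carboxylate F3; any double-bond isomers converge in the next operation. DBU in warm toluene should then eliminate toluenesulfinate and tautomerise the product to the pyrrole. The fallback returns to the route at ester 11.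

Step 4. The N-metalated aluminium alkoxide may ionise to an azafulvene and be reduced further to the 2-methylpyrrole. The free carbinol may also oligomerise through the same cation during work-up or concentration. The fallback avoids the carbinol altogether and sets out from ester 11. Saponification with NaOH in aqueous THF/MeOH and careful neutralisation should give 3-henicosyl-1H-pyrrole-2-carboxylic acid F4; strong acid is avoided because of decarboxylation. Coupling with N,O-dimethylhydroxylamine hydrochloride 2 (EDC·HCl, HOBt, iPr2NEt, CH2Cl2) should give 3-henicosyl-N-methoxy-N-methyl-1H-pyrrole-2-carboxamide F5. LiAlH4 in THF at −20 to 0 °C should then stop at the chelated tetrahedral adduct and release the aldehyde on quench. The fallback returns to the route at target 13, so step 5 is not needed.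

Step 2. N,O-Dimethylhydroxylamine set free at the quench may add in conjugate fashion to the terminal ynone and give a β-aminoenone. The ynone may also oligomerise if it meets basic magnesium salts before neutralisation. The fallback removes the amine before any ynone exists and sets out from Weinreb amide 4. LiAlH4 in THF at 0 °C should give docosanal F6. Addition of ethynylmagnesium bromide 5 in THF at 0 °C should give racemic tetracos-1-yn-3-ol F7. Oxidation of the propargylic alcohol with Dess–Martin periodinane in CH2Cl2 (or Jones reagent in acetone) should give the ynone. The fallback returns to the route at 7.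

**Further compounds**

F1 | step 3 | tetracos-1-en-3-one | CCCCCCCCCCCCCCCCCCCCCC(=O)C=C
F2 | step 3 | methyl 3-henicosyl-3-hydroxy-1-tosylpyrrolidine-2-carboxylate (racemic mixture of diastereomers) | CCCCCCCCCCCCCCCCCCCCCC1(O)CCN(S(=O)(=O)c2ccc(C)cc2)C1C(=O)OC
F3 | step 3 | methyl 3-henicosyl-1-tosyl-2,5-dihydro-1H-pyrrole-2-carboxylate (racemic) | CCCCCCCCCCCCCCCCCCCCCC1=CCN(S(=O)(=O)c2ccc(C)cc2)C1C(=O)OC
F4 | step 4 | 3-henicosyl-1H-pyrrole-2-carboxylic acid | CCCCCCCCCCCCCCCCCCCCCc1cc[nH]c1C(=O)O
F5 | step 4 | 3-henicosyl-N-methoxy-N-methyl-1H-pyrrole-2-carboxamide | CCCCCCCCCCCCCCCCCCCCCc1cc[nH]c1C(=O)N(C)OC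
F6 | step 2 | docosanal | CCCCCCCCCCCCCCCCCCCCCC=O
F7 | step 2 | tetracos-1-yn-3-ol (racemic) | CCCCCCCCCCCCCCCCCCCCCC(O)C#C
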